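The route rests on cutting dioxane ring B at both aryl ether bonds, C8–O4' and C7–O5'. It exploits the vicinal dioxygenation of the C7–C8–C9 chain: C7 carries ring A and O5', C8 carries methyl C9 and O4', the oxygen next to the ring C methoxy. A propargylic three-carbon electrophile maps onto this pattern, with C9 arriving as an exocyclic methylene. In one operation, palladium and a chiral bisphosphine should join a catechol ester and a racemic 1-arylpropargyl carbonate, close ring B, decide which oxygen goes to which carbon and set C7. Radical hydrogenation then sets C8 trans, and the ester is extended to the (E)-propenol.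

Key step: step 2

Atom labels: C7 is the benzylic carbon of ring B, C8 the methyl-bearing carbon and C9 the methyl carbon. O4' is the ring C oxygen para to the side chain and O5' the one meta to it. Compound names use systematic benzodioxine locants. The target is (7R,8R), trans.

The sense of induction for an aryl-bearing allyl terminus cannot be derived with confidence, so the hand of BINAP is left open, and whichever antipode is found to lead to (R)-C7 is taken for step 2.

Design notes:
- The benzoate and the carbonate carry the same methoxy group, so alkoxide exchange in step 2 is degenerate.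
- The ester is kept through step 3 because an aldehyde or an enoate on ring C would compete for the manganese hydride.
- Compound 6 is an acid-sensitive enol ether that can slip into the achiral endocyclic alkene. It is therefore purified on Et3N-washed silica and carried on at once.

Step 1
Reactants: 1 3,4,5-trimethoxybenzaldehyde; 2 ethynylmagnesium bromide
Product: 4 racemic methyl 1-(3,4,5-trimethoxyphenyl)prop-2-yn-1-yl carbonate, via bromomagnesium alkoxide 3 (not isolated)
Conditions: 2 (1.2 equiv), THF, 0 °C; then ClCO2Me (1.5 equiv), 0 °C to rt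
Reagents that add atoms: methyl chloroformate, COC(=O)Cl
Why: Grignard 1,2-addition to the aldehyde gives the magnesium alkoxide, which the chloroformate O-acylates in the same flask; the carbinol centre is left racemic on purpose because step 2 is stereoconvergent.

Step 2
Reactants: 4 racemic methyl 1-(3,4,5-trimethoxyphenyl)prop-2-yn-1-yl carbonate; 5 methyl 3,4-dihydroxy-5-methoxybenzoate
Product: 6 methyl (3R)-8-methoxy-2-methylidene-3-(3,4,5-trimethoxyphenyl)-2,3-dihydro-1,4-benzodioxine-6-carboxylate
Conditions: 5 (1.1 equiv), Pd2(dba)3 (2.5 mol %), BINAP (6 mol %; ligand antipode chosen for (R)-6), THF, 0 °C to rt, Ar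
Reagents that add atoms: none
Why: Zerovalent palladium ionises 4 with loss of CO2 to a cationic η3-propargyl/allenyl complex, and the methoxide set free deprotonates 5 at its most acidic site, the 4-OH para to the ester (O4'). This phenoxide adds to the central carbon (C8), and proton transfer from the neighbouring 3-OH converts the adduct into a 2-aryloxy-π-allyl complex over C7–C8–C9; the closest known reaction type is the palladium-catalysed annulation of benzene-1,2-diols with propargylic carbonates, which has enantioselective versions with secondary carbonates and BINAP. Ring B closes when O5' attacks benzylic C7 anti to the metal, a six-membered closure that is exo with respect to the departing C7–Pd bond and leaves C8=C9 as the exocyclic methylene. C7 is the only new stereocentre and is controlled by the ligand alone, because the diastereomeric π-allyl complexes exchange faces by π–σ–π slippage through the unsubstituted C9 terminus before they close, so that both enantiomers of 4 converge on (R)-6. Two regiochemical choices are needed: O4' must react before O5', which the acidity gap created by the para ester secures, and O5' must choose C7 over C9, which the donor aryl group (positive charge at the benzylic terminus) and the steric pressure of the bisphosphine (longer Pd–C7 bond) should favour. Closure at C9 and re-ionisation of 6 both lead to the conjugated, achiral benzylidene isomer, so the reaction is run cold and stopped as soon as 4 is consumed.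

Step 3
Reactants: 6 methyl (3R)-8-methoxy-2-methylidene-3-(3,4,5-trimethoxyphenyl)-2,3-dihydro-1,4-benzodioxine-6-carboxylate
Product: 7 methyl (2R,3R)-8-methoxy-2-methyl-3-(3,4,5-trimethoxyphenyl)-2,3-dihydro-1,4-benzodioxine-6-carboxylate (trans)
Conditions: Mn(dpm)3 (10 mol %), PhSiH3 (1.5 equiv), t-BuOOH (1.5 equiv), degassed i-PrOH, rt, Ar
Reagents that add atoms: none
Why: Metal-hydride hydrogen-atom-transfer hydrogenation (Mukaiyama-type radical hydrogenation): the manganese hydride formed from trivalent Mn(dpm)3 and the silane gives H to the terminal C9 of the electron-rich 1,1-disubstituted enol ether, and the tertiary α-oxy radical at C8 accepts the second H in a late, product-like transition state that should put methyl C9 and ring A both pseudo-equatorial (trans, 8R), while C7, the ester and the aryl ethers are not touched.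

Step 4
Reactants: 7 methyl (2R,3R)-8-methoxy-2-methyl-3-(3,4,5-trimethoxyphenyl)-2,3-dihydro-1,4-benzodioxine-6-carboxylate
Product: 8 [(2R,3R)-8-methoxy-2-methyl-3-(3,4,5-trimethoxyphenyl)-2,3-dihydro-1,4-benzodioxin-6-yl]methanol
Conditions: i-Bu2AlH (2.5 equiv), CH2Cl2, −78 to 0 °C; aq. potassium sodium tartrate
Reagents that add atoms: none
Why: Hydride reduction of an aromatic methyl ester to the benzylic alcohol, a reaction to which the aryl ethers and both stereocentres of ring B are inert.

Step 5
Reactants: 8 [(2R,3R)-8-methoxy-2-methyl-3-(3,4,5-trimethoxyphenyl)-2,3-dihydro-1,4-benzodioxin-6-yl]methanol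
Product: 10 ethyl (2E)-3-[(2R,3R)-8-methoxy-2-methyl-3-(3,4,5-trimethoxyphenyl)-2,3-dihydro-1,4-benzodioxin-6-yl]prop-2-enoate, via benzodioxane-6-carbaldehyde 9 (not isolated)
Conditions: MnO2 (10 equiv), Ph3P=CHCO2Et (1.3 equiv), CH2Cl2, rt to reflux
Reagents that add atoms: (ethoxycarbonylmethylidene)triphenylphosphorane, CCOC(=O)C=P(c1ccccc1)(c1ccccc1)c1ccccc1
Why: Tandem oxidation–Wittig olefination: MnO2 oxidises only the benzylic alcohol, and the aldehyde is trapped as it forms by the stabilised ylide, which with aromatic aldehydes should give the E enoate.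

Step 6
Reactants: 10 ethyl (2E)-3-[(2R,3R)-8-methoxy-2-methyl-3-(3,4,5-trimethoxyphenyl)-2,3-dihydro-1,4-benzodioxin-6-yl]prop-2-enoate
Product: 11 (2E)-3-[(2R,3R)-8-methoxy-2-methyl-3-(3,4,5-trimethoxyphenyl)-2,3-dihydro-1,4-benzodioxin-6-yl]prop-2-en-1-ol (target)
Conditions: i-Bu2AlH (2.5 equiv), CH2Cl2, −78 °C; aq. potassium sodium tartrate
Reagents that add atoms: none
Why: 1,2-Reduction of an α,β-unsaturated ester by i-Bu2AlH at low temperature stops at the allylic alcohol and leaves the E alkene and ring B unchanged.

Compound list
1 | 3,4,5-trimethoxybenzaldehyde | COc1cc(C=O)cc(OC)c1OC | starting material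
2 | ethynylmagnesium bromide | C#C[Mg]Br | starting material
3 | bromomagnesium 1-(3,4,5-trimethoxyphenyl)prop-2-yn-1-olate (racemic, not isolated) | C#CC(O[Mg]Br)c1cc(OC)c(OC)c(OC)c1 | intermediate
4 | methyl 1-(3,4,5-trimethoxyphenyl)prop-2-yn-1-yl carbonate (racemic) | COC(=O)OC(C#C)c1cc(OC)c(OC)c(OC)c1 | intermediate
5 | methyl 3,4-dihydroxy-5-methoxybenzoate | COC(=O)c1cc(O)c(O)c(OC)c1 | starting material
6 | methyl (3R)-8-methoxy-2-methylidene-3-(3,4,5-trimethoxyphenyl)-2,3-dihydro-1,4-benzodioxine-6-carboxylate | COc1cc([C@H]2Oc3cc(C(=O)OC)cc(OC)c3OC2=C)cc(OC)c1OC | intermediate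
7 | methyl (2R,3R)-8-methoxy-2-methyl-3-(3,4,5-trimethoxyphenyl)-2,3-dihydro-1,4-benzodioxine-6-carboxylate (trans) | COc1cc([C@H]2Oc3cc(C(=O)OC)cc(OC)c3O[C@@H]2C)cc(OC)c1OC | intermediate
8 | [(2R,3R)-8-methoxy-2-methyl-3-(3,4,5-trimethoxyphenyl)-2,3-dihydro-1,4-benzodioxin-6-yl]methanol | COc1cc([C@H]2Oc3cc(CO)cc(OC)c3O[C@@H]2C)cc(OC)c1OC | intermediate
9 | (2R,3R)-8-methoxy-2-methyl-3-(3,4,5-trimethoxyphenyl)-2,3-dihydro-1,4-benzodioxine-6-carbaldehyde (not isolated) | COc1cc([C@H]2Oc3cc(C=O)cc(OC)c3O[C@@H]2C)cc(OC)c1OC | intermediate
10 | ethyl (2E)-3-[(2R,3R)-8-methoxy-2-methyl-3-(3,4,5-trimethoxyphenyl)-2,3-dihydro-1,4-benzodioxin-6-yl]prop-2-enoate | COc1cc([C@H]2Oc3cc(/C=C/C(=O)OCC)cc(OC)c3O[C@@H]2C)cc(OC)c1OC | intermediate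
11 | (2E)-3-[(2R,3R)-8-methoxy-2-methyl-3-(3,4,5-trimethoxyphenyl)-2,3-dihydro-1,4-benzodioxin-6-yl]prop-2-en-1-ol | COc1cc([C@H]2Oc3cc(/C=C/CO)cc(OC)c3O[C@@H]2C)cc(OC)c1OC | target

Total step count: 6.
Longest linear sequence: 6 steps (1 → 4 → 6 → 7 → 8 → 10 → 11). Compound 5 is bought and enters at step 2.

Steps most likely to fail

**1. Step 2.**
- What may go wrong:
  - The tethered phenoxide may close at the unsubstituted C9 terminus.
  - The product may be re-ionised by the catalyst, which drains material into the conjugated benzylidene isomer.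
  - The less acidic phenol may form the first C–O bond.
  - Facial discrimination may be weak with an aryl group on the allyl terminus.
- Fallback: it sets out from 5 and comes back at 7, so steps 2 and 3 are both replaced. C8 is taken from the chiral pool and C7 is set by thermodynamic ring closure.
- 3,4,5-Trimethoxyphenylmagnesium bromide is added to (S)-2-[(tert-butyldimethylsilyl)oxy]-N-methoxy-N-methylpropanamide. This gives (2S)-2-[(tert-butyldimethylsilyl)oxy]-1-(3,4,5-trimethoxyphenyl)propan-1-one F1.
- n-Bu4NF buffered with AcOH then frees (2S)-2-hydroxy-1-(3,4,5-trimethoxyphenyl)propan-1-one F2.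
- Mitsunobu etherification of F2 with 5 (PPh3, DIAD, THF) engages the more acidic 4-OH and inverts the carbinol carbon. It gives methyl 3-hydroxy-5-methoxy-4-{[(2R)-1-oxo-1-(3,4,5-trimethoxyphenyl)propan-2-yl]oxy}benzoate F3.
- NaBH4 in MeOH reduces only the ketone, giving methyl 3-hydroxy-4-{[(2R)-1-hydroxy-1-(3,4,5-trimethoxyphenyl)propan-2-yl]oxy}-5-methoxybenzoate F4 as both C7 epimers.
- Catalytic p-TsOH in toluene closes the free 3-OH onto the benzylic cation, which should bring both epimers to trans 7.

**2. Step 3.**
- What may go wrong: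
  - Hydrogen may reach the C8 radical from the face anti to a pseudo-axial ring A, which gives the cis relationship.
  - The C8 radical may expel O5' by β-scission of the weak benzylic C7–O5' bond.
  - The C8 radical may return H7 to the metal, which moves the alkene into ring B and erases C7.
  - Any cis isomer must be removed by chromatography and not equilibrated, because acid equilibration inverts C7 and would feed the enantiomeric trans series.
- Fallback: it sets out from 4 and 5 and comes back at 7. It is a stereochemical relay through the opposite C7 configuration.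
- The annulation is run with the BINAP antipode that furnishes methyl (3S)-8-methoxy-2-methylidene-3-(3,4,5-trimethoxyphenyl)-2,3-dihydro-1,4-benzodioxine-6-carboxylate F5.
- Surface hydrogenation (H2, Rh/Al2O3, EtOAc) adds anti to ring A and fixes C8 as R. The product is cis methyl (2R,3S)-8-methoxy-2-methyl-3-(3,4,5-trimethoxyphenyl)-2,3-dihydro-1,4-benzodioxine-6-carboxylate F6.
- BF3·OEt2 in CH2Cl2 then ionises the benzylic C7–O5' bond reversibly and lets it re-close to the more stable trans isomer. This inverts C7 from S to R and gives 7.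

**3. Step 5.**
- What may go wrong:
  - The oxidation may stall on the MnO2 surface.
  - The olefination may leak to the Z enoate.
- Fallback: it sets out from 8 and comes back at 11, so steps 5 and 6 are both replaced. The side chain is built by olefin metathesis instead of carbonyl olefination followed by reduction.
- Dess–Martin periodinane gives 9, now isolated.
- Methylenation with Ph3P=CH2 gives (2R,3R)-7-ethenyl-5-methoxy-3-methyl-2-(3,4,5-trimethoxyphenyl)-2,3-dihydro-1,4-benzodioxine F7.
- Cross metathesis of F7 with (Z)-but-2-ene-1,4-diol, using the second-generation Hoveyda–Grubbs catalyst in CH2Cl2, should deliver the E allylic alcohol 11 under thermodynamic control.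

Further compounds
F1 | step 2 | (2S)-2-[(tert-butyldimethylsilyl)oxy]-1-(3,4,5-trimethoxyphenyl)propan-1-one | C[C@H](O[Si](C)(C)C(C)(C)C)C(=O)c1cc(OC)c(OC)c(OC)c1
F2 | step 2 | (2S)-2-hydroxy-1-(3,4,5-trimethoxyphenyl)propan-1-one | C[C@H](O)C(=O)c1cc(OC)c(OC)c(OC)c1
F3 | step 2 | methyl 3-hydroxy-5-methoxy-4-{[(2R)-1-oxo-1-(3,4,5-trimethoxyphenyl)propan-2-yl]oxy}benzoate | C[C@@H](Oc1c(O)cc(C(=O)OC)cc1OC)C(=O)c1cc(OC)c(OC)c(OC)c1
F4 | step 2 | methyl 3-hydroxy-4-{[(2R)-1-hydroxy-1-(3,4,5-trimethoxyphenyl)propan-2-yl]oxy}-5-methoxybenzoate (both C7 epimers) | C[C@@H](Oc1c(O)cc(C(=O)OC)cc1OC)C(O)c1cc(OC)c(OC)c(OC)c1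
F5 | step 3 | methyl (3S)-8-methoxy-2-methylidene-3-(3,4,5-trimethoxyphenyl)-2,3-dihydro-1,4-benzodioxine-6-carboxylate | COc1cc([C@@H]2Oc3cc(C(=O)OC)cc(OC)c3OC2=C)cc(OC)c1OC
F6 | step 3 | methyl (2R,3S)-8-methoxy-2-methyl-3-(3,4,5-trimethoxyphenyl)-2,3-dihydro-1,4-benzodioxine-6-carboxylate (cis) | COc1cc([C@@H]2Oc3cc(C(=O)OC)cc(OC)c3O[C@@H]2C)cc(OC)c1OC
F7 | step 5 | (2R,3R)-7-ethenyl-5-methoxy-3-methyl-2-(3,4,5-trimethoxyphenyl)-2,3-dihydro-1,4-benzodioxine | COc1cc([C@H]2Oc3cc(C=C)cc(OC)c3O[C@@H]2C)cc(OC)c1OC
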